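**Plan**
- Locants: C7 = guaiacyl-bearing carbon, C7' = carbon bearing the central aryl ring, C8/C8' = ring-fusion carbons, C9/C9' = OCH2 carbons, C7''–C9'' = arylglycerol chain.
- Cuts, in retrosynthetic order: C7''–C8'' (glycolate aldol) and aryl O–C8'' (phenol alkylation); O–C9' of the guaiacyl-bearing ring (lactone reduction and re-closure); C8'–C7' (carbenoid C–H insertion); the C9–O benzyl ether; C7–C8 (succinate aldol).
- Enabling feature: the ring O–C7'–C8'–C8–C9 holds its aryl group endo (cis to C9') and C7' is a benzylic ether CH, which is what a C8' carbenoid gives by inserting into an ArCH2–O–C9 arm.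
- Forward order: aldol/lactonisation gives the trans γ-lactone (C7, C8); etherification at C9 and diazo transfer at C8'; the insertion closes the aryl-bearing tetrahydrofuran; the lactone is reduced and re-closed as the second tetrahydrofuran; the side chain is then attached to the central phenol.
- Stereochemistry: C7/C8 from an Evans syn aldol with the (R)-auxiliary; C8'/C7' from the insertion (cis fusion, endo aryl); C7''/C8'' (threo, R,R) from an Evans syn glycolate aldol with the (S)-auxiliary.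

Key step: step 10

Remark: O-benzylvanillin, 4-benzyloxy-3,5-dimethoxybenzaldehyde, methyl 4-chloro-4-oxobutanoate and both enantiomers of 4-benzyl-2-oxazolidinone are taken as purchased; the endo benzylic ether at C7' is acid-labile, so every step after it is formed is kept neutral or basic as far as possible.

**Route**

Step 1
Reactants: 1 (R)-4-benzyl-2-oxazolidinone; 2 methyl 4-chloro-4-oxobutanoate
Product: 3 (R)-4-benzyl-3-(4-methoxy-4-oxobutanoyl)oxazolidin-2-one
Conditions: n-BuLi, THF, −78 °C; then 2, −78 → 0 °C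
Reagents that add atoms: none
Why: N-acylation of the lithiated oxazolidinone by an acid chloride is the standard entry to Evans imides and leaves the methyl ester untouched at low temperature.

Step 2
Reactants: 3 (R)-4-benzyl-3-(4-methoxy-4-oxobutanoyl)oxazolidin-2-one; 4 4-(benzyloxy)-3-methoxybenzaldehyde
Product: 6 (R)-4-benzyl-3-{(2R,3R)-2-[4-(benzyloxy)-3-methoxyphenyl]-5-oxotetrahydrofuran-3-carbonyl}oxazolidin-2-one, via syn-aldol adduct 5 (not isolated)
Conditions: n-Bu2BOTf, Et3N, CH2Cl2, −78 → 0 °C; 4, −78 → 0 °C; MeOH, pH 7 buffer, 30% H2O2, 0 °C; then cat. PPTS, CH2Cl2, rt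
Reagents that add atoms: none
Why: Evans syn aldol, in which the Z boron enolate of the imide (the ester is not enolised) adds through a Zimmerman–Traxler chair on the face away from the auxiliary benzyl group to set C7 (R) and C8, after which the benzylic hydroxyl closes onto the methyl ester to give the trans-4,5-disubstituted γ-lactone.

Step 3
Reactants: 6 (R)-4-benzyl-3-{(2R,3R)-2-[4-(benzyloxy)-3-methoxyphenyl]-5-oxotetrahydrofuran-3-carbonyl}oxazolidin-2-one
Product: 7 (2R,3R)-2-[4-(benzyloxy)-3-methoxyphenyl]-5-oxotetrahydrofuran-3-carboxylic acid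
Conditions: LiOH, 30% H2O2, THF–H2O, 0 °C; Na2SO3; 1 M HCl
Reagents that add atoms: hydrogen peroxide, OO
Why: Auxiliary cleavage by lithium hydroperoxide, which attacks the exocyclic imide carbonyl; any lactone opened by hydroxide should re-close on acidification because the hydroxy diacid can form only this γ-lactone.

Step 4
Reactants: 7 (2R,3R)-2-[4-(benzyloxy)-3-methoxyphenyl]-5-oxotetrahydrofuran-3-carboxylic acid
Product: 8 (4S,5R)-5-[4-(benzyloxy)-3-methoxyphenyl]-4-(hydroxymethyl)dihydrofuran-2(3H)-one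
Conditions: BH3·SMe2, THF, 0 °C → rt; MeOH
Reagents that add atoms: none
Why: Chemoselective borane reduction of a carboxylic acid beside a lactone (via the acyloxyborane) should give the C9 alcohol without an alkoxide stage, which avoids base-induced translactonisation.

Step 5
Reactants: 9 syringaldehyde
Product: 10 4-(tert-butyldimethylsilyloxy)-3,5-dimethoxybenzaldehyde
Conditions: TBSCl, imidazole, DMF, rt
Reagents that add atoms: tert-butyldimethylsilyl chloride, CC(C)(C)[Si](C)(C)Cl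
Why: Imidazole-promoted silylation masks the central-ring phenol with a group that should survive hydride, mild acid and the carbenoid step and is later removed by fluoride in the presence of the benzyl ether.

Step 6
Reactants: 10 4-(tert-butyldimethylsilyloxy)-3,5-dimethoxybenzaldehyde
Product: 11 [4-(tert-butyldimethylsilyloxy)-3,5-dimethoxyphenyl]methanol
Conditions: NaBH4, MeOH, 0 °C
Reagents that add atoms: none
Why: Borohydride reduction of an aryl aldehyde to the benzylic alcohol, with the hindered aryl silyl ether expected to remain intact at 0 °C.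

Step 7
Reactants: 11 [4-(tert-butyldimethylsilyloxy)-3,5-dimethoxyphenyl]methanol
Product: 12 4-(tert-butyldimethylsilyloxy)-3,5-dimethoxybenzyl 2,2,2-trichloroacetimidate
Conditions: Cl3CCN, cat. DBU, CH2Cl2, 0 °C
Reagents that add atoms: trichloroacetonitrile, ClC(Cl)(Cl)C#N
Why: Base-catalysed addition of the alcohol to trichloroacetonitrile (trichloroacetimidate formation) gives a benzyl donor that can be activated by acid alone.

Step 8
Reactants: 8 (4S,5R)-5-[4-(benzyloxy)-3-methoxyphenyl]-4-(hydroxymethyl)dihydrofuran-2(3H)-one; 12 4-(tert-butyldimethylsilyloxy)-3,5-dimethoxybenzyl 2,2,2-trichloroacetimidate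
Product: 13 (4S,5R)-5-[4-(benzyloxy)-3-methoxyphenyl]-4-{[4-(tert-butyldimethylsilyloxy)-3,5-dimethoxybenzyl]oxymethyl}dihydrofuran-2(3H)-one
Conditions: cat. CSA, CH2Cl2, 0 °C → rt
Reagents that add atoms: none
Why: Acid-catalysed trichloroacetimidate benzylation, as used for p-methoxybenzyl ethers, etherifies the primary alcohol without forming its alkoxide, so the lactone should not migrate to the C9 oxygen.

Step 9
Reactants: 13 (4S,5R)-5-[4-(benzyloxy)-3-methoxyphenyl]-4-{[4-(tert-butyldimethylsilyloxy)-3,5-dimethoxybenzyl]oxymethyl}dihydrofuran-2(3H)-one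
Product: 15 (4S,5R)-5-[4-(benzyloxy)-3-methoxyphenyl]-4-{[4-(tert-butyldimethylsilyloxy)-3,5-dimethoxybenzyl]oxymethyl}-3-diazodihydrofuran-2(3H)-one, via trifluoroacetyl lactone 14 (not isolated)
Conditions: LiHMDS, THF, −78 °C; CF3CO2CH2CF3; aq. HCl; then MsN3, Et3N, H2O (1 equiv), MeCN, rt
Reagents that add atoms: methanesulfonyl azide, CS(=O)(=O)N=[N+]=[N-]; 2,2,2-trifluoroethyl trifluoroacetate, O=C(OCC(F)(F)F)C(F)(F)F (its CF3CO group is carried only by 14 and is lost again)
Why: Detrifluoroacetylative (Regitz-type) diazo transfer: the lactone enolate is C-trifluoroacetylated at C8', and the activated position then accepts the diazo group from the sulfonyl azide with loss of the acyl group, C7 and C8 being untouched because C8 carries no leaving group.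

Step 10
Reactants: 15 (4S,5R)-5-[4-(benzyloxy)-3-methoxyphenyl]-4-{[4-(tert-butyldimethylsilyloxy)-3,5-dimethoxybenzyl]oxymethyl}-3-diazodihydrofuran-2(3H)-one
Product: 16 (3R,3aS,6S,6aR)-3-[4-(benzyloxy)-3-methoxyphenyl]-6-[4-(tert-butyldimethylsilyloxy)-3,5-dimethoxyphenyl]tetrahydro-1H,3H-furo[3,4-c]furan-1-one
Conditions: Rh2(OAc)4 (2 mol %), CH2Cl2, rt, slow addition of 15
Reagents that add atoms: none
Why: Dirhodium tetraacetate expels N2 from 15 to give an electrophilic rhodium carbenoid at C8', which inserts in a concerted, asynchronous three-centre step into a benzylic C7'–H bond made hydridic by the ether oxygen and the electron-rich ring; this is the known 1,5 C–H insertion of α-diazo-γ-butyrolactones into benzyl ether C–H bonds. The tetrahydrofuran O–C7'–C8'–C8–C9 closes through a five-membered transition state on the three-atom C8–C9–O tether, so it can only be cis-fused to the lactone and C8' is set by C8. At C7' the two diastereotopic hydrogens compete, and in the chair-like insertion transition state the aryl group should sit pseudo-equatorial, away from the carboxylate ligands on rhodium, which places it on the concave face, cis to C9' (endo); the step is kinetic, so the endo isomer that acid equilibration would erase is kept. The selectivities needed are 1,5-insertion over 1,2-hydride shift from C8–H, over attack on the arenes, and endo over exo; the activated ether C–H, the short tether and the trans C7 aryl group, which lies on the face opposite the reacting arm, should secure them.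

Step 11
Reactants: 16 (3R,3aS,6S,6aR)-3-[4-(benzyloxy)-3-methoxyphenyl]-6-[4-(tert-butyldimethylsilyloxy)-3,5-dimethoxyphenyl]tetrahydro-1H,3H-furo[3,4-c]furan-1-one
Product: 17 (R)-[4-(benzyloxy)-3-methoxyphenyl]{(3S,4S,5S)-5-[4-(tert-butyldimethylsilyloxy)-3,5-dimethoxyphenyl]-4-(hydroxymethyl)tetrahydrofuran-3-yl}methanol
Conditions: LiAlH4, THF, 0 °C
Reagents that add atoms: none
Why: Hydride reduction of the lactone to the diol turns C9' into a primary carbinol and frees the C7 benzylic hydroxyl without touching any stereocentre.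

Step 12
Reactants: 17 (R)-[4-(benzyloxy)-3-methoxyphenyl]{(3S,4S,5S)-5-[4-(tert-butyldimethylsilyloxy)-3,5-dimethoxyphenyl]-4-(hydroxymethyl)tetrahydrofuran-3-yl}methanol
Product: 19 (1S,3aS,4R,6aS)-4-[4-(benzyloxy)-3-methoxyphenyl]-1-[4-(tert-butyldimethylsilyloxy)-3,5-dimethoxyphenyl]tetrahydro-1H,3H-furo[3,4-c]furan, via primary mesylate 18 (not isolated)
Conditions: MsCl (1.1 equiv), Et3N, CH2Cl2, 0 °C → rt
Reagents that add atoms: methanesulfonyl chloride, CS(=O)(=O)Cl (its group is carried only by 18)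
Why: Selective sulfonylation of the primary alcohol followed by intramolecular Williamson etherification (5-exo-tet attack of the C7 hydroxyl on C9') closes the second ring without breaking a bond at C7, so the exo guaiacyl group is retained and the basic medium should leave the endo C7' centre alone.

Step 13
Reactants: 19 (1S,3aS,4R,6aS)-4-[4-(benzyloxy)-3-methoxyphenyl]-1-[4-(tert-butyldimethylsilyloxy)-3,5-dimethoxyphenyl]tetrahydro-1H,3H-furo[3,4-c]furan
Product: 20 4-{(1S,3aS,4R,6aS)-4-[4-(benzyloxy)-3-methoxyphenyl]tetrahydro-1H,3H-furo[3,4-c]furan-1-yl}-2,6-dimethoxyphenol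
Conditions: TBAF, THF, 0 °C
Reagents that add atoms: none
Why: Fluoride desilylation frees only the central phenol, the benzyl ether on the guaiacyl ring being inert to fluoride.

Step 14
Reactants: 21 (S)-4-benzyl-2-oxazolidinone; 22 bromoacetyl bromide
Product: 23 (S)-4-benzyl-3-(2-bromoacetyl)oxazolidin-2-one
Conditions: n-BuLi, THF, −78 °C; then 22, −78 °C
Reagents that add atoms: none
Why: N-acylation of the lithiated oxazolidinone at the acyl bromide, which is far more reactive than the alkyl bromide at −78 °C.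

Step 15
Reactants: 20 4-{(1S,3aS,4R,6aS)-4-[4-(benzyloxy)-3-methoxyphenyl]tetrahydro-1H,3H-furo[3,4-c]furan-1-yl}-2,6-dimethoxyphenol; 23 (S)-4-benzyl-3-(2-bromoacetyl)oxazolidin-2-one
Product: 24 (S)-4-benzyl-3-[2-(4-{(1S,3aS,4R,6aS)-4-[4-(benzyloxy)-3-methoxyphenyl]tetrahydro-1H,3H-furo[3,4-c]furan-1-yl}-2,6-dimethoxyphenoxy)acetyl]oxazolidin-2-one
Conditions: K2CO3, acetone, rt
Reagents that add atoms: none
Why: Williamson ether synthesis at an α-bromo imide, where SN2 displacement by the hindered phenoxide should be faster than attack at either imide carbonyl.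

Step 16
Reactants: 24 (S)-4-benzyl-3-[2-(4-{(1S,3aS,4R,6aS)-4-[4-(benzyloxy)-3-methoxyphenyl]tetrahydro-1H,3H-furo[3,4-c]furan-1-yl}-2,6-dimethoxyphenoxy)acetyl]oxazolidin-2-one; 25 4-(benzyloxy)-3,5-dimethoxybenzaldehyde
Product: 26 (S)-4-benzyl-3-[(2S,3R)-3-[4-(benzyloxy)-3,5-dimethoxyphenyl]-2-(4-{(1S,3aS,4R,6aS)-4-[4-(benzyloxy)-3-methoxyphenyl]tetrahydro-1H,3H-furo[3,4-c]furan-1-yl}-2,6-dimethoxyphenoxy)-3-hydroxypropanoyl]oxazolidin-2-one
Conditions: n-Bu2BOTf, i-Pr2NEt (excess over boron), CH2Cl2, −78 → 0 °C; 25, −78 → 0 °C; MeOH, pH 7 buffer, 30% H2O2, 0 °C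
Reagents that add atoms: none
Why: Evans syn glycolate aldol, in which the Z boron enolate of the aryloxyacetyl imide adds through a Zimmerman–Traxler chair on the face away from the (S)-auxiliary benzyl group, so the aryloxy and hydroxyl groups end syn (threo) with the 7''R,8''R sense, the remote furofuran centres having no say.

Step 17
Reactants: 26 (S)-4-benzyl-3-[(2S,3R)-3-[4-(benzyloxy)-3,5-dimethoxyphenyl]-2-(4-{(1S,3aS,4R,6aS)-4-[4-(benzyloxy)-3-methoxyphenyl]tetrahydro-1H,3H-furo[3,4-c]furan-1-yl}-2,6-dimethoxyphenoxy)-3-hydroxypropanoyl]oxazolidin-2-one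
Product: 27 (1R,2R)-1-[4-(benzyloxy)-3,5-dimethoxyphenyl]-2-(4-{(1S,3aS,4R,6aS)-4-[4-(benzyloxy)-3-methoxyphenyl]tetrahydro-1H,3H-furo[3,4-c]furan-1-yl}-2,6-dimethoxyphenoxy)propane-1,3-diol
Conditions: LiBH4, MeOH (1 equiv), THF, 0 °C
Reagents that add atoms: none
Why: Reductive cleavage of the N-acyl oxazolidinone by lithium borohydride gives the C9'' primary alcohol and releases the auxiliary at a temperature where retro-aldol and epimerisation at C8'' should not compete.

Step 18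
Reactants: 27 (1R,2R)-1-[4-(benzyloxy)-3,5-dimethoxyphenyl]-2-(4-{(1S,3aS,4R,6aS)-4-[4-(benzyloxy)-3-methoxyphenyl]tetrahydro-1H,3H-furo[3,4-c]furan-1-yl}-2,6-dimethoxyphenoxy)propane-1,3-diol
Product: 28 (1R,2R)-1-(4-hydroxy-3,5-dimethoxyphenyl)-2-(4-{(1S,3aS,4R,6aS)-4-(4-hydroxy-3-methoxyphenyl)tetrahydro-1H,3H-furo[3,4-c]furan-1-yl}-2,6-dimethoxyphenoxy)propane-1,3-diol (CNP0317965.1)
Conditions: H2 (1 atm), 10% Pd/C, EtOAc–MeOH, rt, stopped at full debenzylation
Reagents that add atoms: none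
Why: Catalytic hydrogenolysis of the two aryl benzyl ethers under neutral conditions, where aryl O-benzyl cleavage should be much faster than cleavage of the dialkyl benzylic ethers of the furofuran or of the C7'' carbinol.

**Compound list**

1 | (R)-4-benzyl-2-oxazolidinone | O=C1OC[C@@H](Cc2ccccc2)N1 | starting material
2 | methyl 4-chloro-4-oxobutanoate | COC(=O)CCC(Cl)=O | starting material
3 | (R)-4-benzyl-3-(4-methoxy-4-oxobutanoyl)oxazolidin-2-one | COC(=O)CCC(=O)N1C(=O)OC[C@H]1Cc1ccccc1 | intermediate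
4 | 4-(benzyloxy)-3-methoxybenzaldehyde | COc1cc(C=O)ccc1OCc1ccccc1 | starting material
5 | methyl (3R,4R)-4-[4-(benzyloxy)-3-methoxyphenyl]-3-{[(R)-4-benzyl-2-oxooxazolidin-3-yl]carbonyl}-4-hydroxybutanoate | COC(=O)C[C@H]([C@@H](O)c1ccc(OCc2ccccc2)c(OC)c1)C(=O)N1C(=O)OC[C@H]1Cc1ccccc1 | intermediate (not isolated)
6 | (R)-4-benzyl-3-{(2R,3R)-2-[4-(benzyloxy)-3-methoxyphenyl]-5-oxotetrahydrofuran-3-carbonyl}oxazolidin-2-one | O=C1C[C@@H](C(=O)N2C(=O)OC[C@H]2Cc2ccccc2)[C@H](c2ccc(OCc3ccccc3)c(OC)c2)O1 | intermediate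
7 | (2R,3R)-2-[4-(benzyloxy)-3-methoxyphenyl]-5-oxotetrahydrofuran-3-carboxylic acid | O=C1C[C@@H](C(=O)O)[C@H](c2ccc(OCc3ccccc3)c(OC)c2)O1 | intermediate
8 | (4S,5R)-5-[4-(benzyloxy)-3-methoxyphenyl]-4-(hydroxymethyl)dihydrofuran-2(3H)-one | O=C1C[C@@H](CO)[C@H](c2ccc(OCc3ccccc3)c(OC)c2)O1 | intermediate
9 | syringaldehyde | COc1cc(C=O)cc(OC)c1O | starting material
10 | 4-(tert-butyldimethylsilyloxy)-3,5-dimethoxybenzaldehyde | COc1cc(C=O)cc(OC)c1O[Si](C)(C)C(C)(C)C | intermediate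
11 | [4-(tert-butyldimethylsilyloxy)-3,5-dimethoxyphenyl]methanol | COc1cc(CO)cc(OC)c1O[Si](C)(C)C(C)(C)C | intermediate
12 | 4-(tert-butyldimethylsilyloxy)-3,5-dimethoxybenzyl 2,2,2-trichloroacetimidate | COc1cc(COC(=N)C(Cl)(Cl)Cl)cc(OC)c1O[Si](C)(C)C(C)(C)C | intermediate
13 | (4S,5R)-5-[4-(benzyloxy)-3-methoxyphenyl]-4-{[4-(tert-butyldimethylsilyloxy)-3,5-dimethoxybenzyl]oxymethyl}dihydrofuran-2(3H)-one | O=C1C[C@@H](COCc2cc(OC)c(O[Si](C)(C)C(C)(C)C)c(OC)c2)[C@H](c2ccc(OCc3ccccc3)c(OC)c2)O1 | intermediate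
14 | 3-(trifluoroacetyl) derivative of 13 (C8' unassigned, epimers and enol) | O=C1C(C(=O)C(F)(F)F)[C@@H](COCc2cc(OC)c(O[Si](C)(C)C(C)(C)C)c(OC)c2)[C@H](c2ccc(OCc3ccccc3)c(OC)c2)O1 | intermediate (not isolated)
15 | (4S,5R)-5-[4-(benzyloxy)-3-methoxyphenyl]-4-{[4-(tert-butyldimethylsilyloxy)-3,5-dimethoxybenzyl]oxymethyl}-3-diazodihydrofuran-2(3H)-one | COc1cc([C@@H]2OC(=O)C(=[N+]=[N-])[C@H]2COCc2cc(OC)c(O[Si](C)(C)C(C)(C)C)c(OC)c2)ccc1OCc1ccccc1 | intermediate
16 | (3R,3aS,6S,6aR)-3-[4-(benzyloxy)-3-methoxyphenyl]-6-[4-(tert-butyldimethylsilyloxy)-3,5-dimethoxyphenyl]tetrahydro-1H,3H-furo[3,4-c]furan-1-one | COc1cc([C@@H]2OC(=O)[C@@H]3[C@H]2CO[C@@H]3c2cc(OC)c(O[Si](C)(C)C(C)(C)C)c(OC)c2)ccc1OCc1ccccc1 | intermediate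
17 | (R)-[4-(benzyloxy)-3-methoxyphenyl]{(3S,4S,5S)-5-[4-(tert-butyldimethylsilyloxy)-3,5-dimethoxyphenyl]-4-(hydroxymethyl)tetrahydrofuran-3-yl}methanol | COc1cc([C@H](O)[C@@H]2CO[C@H](c3cc(OC)c(O[Si](C)(C)C(C)(C)C)c(OC)c3)[C@@H]2CO)ccc1OCc1ccccc1 | intermediate
18 | C9' methanesulfonate of 17 | COc1cc([C@H](O)[C@@H]2CO[C@H](c3cc(OC)c(O[Si](C)(C)C(C)(C)C)c(OC)c3)[C@@H]2COS(C)(=O)=O)ccc1OCc1ccccc1 | intermediate (not isolated)
19 | (1S,3aS,4R,6aS)-4-[4-(benzyloxy)-3-methoxyphenyl]-1-[4-(tert-butyldimethylsilyloxy)-3,5-dimethoxyphenyl]tetrahydro-1H,3H-furo[3,4-c]furan | COc1cc([C@@H]2OC[C@@H]3[C@H]2CO[C@@H]3c2cc(OC)c(O[Si](C)(C)C(C)(C)C)c(OC)c2)ccc1OCc1ccccc1 | intermediate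
20 | 4-{(1S,3aS,4R,6aS)-4-[4-(benzyloxy)-3-methoxyphenyl]tetrahydro-1H,3H-furo[3,4-c]furan-1-yl}-2,6-dimethoxyphenol | COc1cc([C@@H]2OC[C@@H]3[C@H]2CO[C@@H]3c2cc(OC)c(O)c(OC)c2)ccc1OCc1ccccc1 | intermediate
21 | (S)-4-benzyl-2-oxazolidinone | O=C1OC[C@H](Cc2ccccc2)N1 | starting material
22 | bromoacetyl bromide | BrCC(Br)=O | starting material
23 | (S)-4-benzyl-3-(2-bromoacetyl)oxazolidin-2-one | BrCC(=O)N1C(=O)OC[C@@H]1Cc1ccccc1 | intermediate
24 | (S)-4-benzyl-3-[2-(4-{(1S,3aS,4R,6aS)-4-[4-(benzyloxy)-3-methoxyphenyl]tetrahydro-1H,3H-furo[3,4-c]furan-1-yl}-2,6-dimethoxyphenoxy)acetyl]oxazolidin-2-one | COc1cc([C@@H]2OC[C@@H]3[C@H]2CO[C@@H]3c2cc(OC)c(OCC(=O)N3C(=O)OC[C@@H]3Cc3ccccc3)c(OC)c2)ccc1OCc1ccccc1 | intermediate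
25 | 4-(benzyloxy)-3,5-dimethoxybenzaldehyde | COc1cc(C=O)cc(OC)c1OCc1ccccc1 | starting material
26 | (S)-4-benzyl-3-[(2S,3R)-3-[4-(benzyloxy)-3,5-dimethoxyphenyl]-2-(4-{(1S,3aS,4R,6aS)-4-[4-(benzyloxy)-3-methoxyphenyl]tetrahydro-1H,3H-furo[3,4-c]furan-1-yl}-2,6-dimethoxyphenoxy)-3-hydroxypropanoyl]oxazolidin-2-one | COc1cc([C@@H]2OC[C@@H]3[C@H]2CO[C@@H]3c2cc(OC)c(O[C@H](C(=O)N3C(=O)OC[C@@H]3Cc3ccccc3)[C@H](O)c3cc(OC)c(OCc4ccccc4)c(OC)c3)c(OC)c2)ccc1OCc1ccccc1 | intermediate
27 | (1R,2R)-1-[4-(benzyloxy)-3,5-dimethoxyphenyl]-2-(4-{(1S,3aS,4R,6aS)-4-[4-(benzyloxy)-3-methoxyphenyl]tetrahydro-1H,3H-furo[3,4-c]furan-1-yl}-2,6-dimethoxyphenoxy)propane-1,3-diol | COc1cc([C@@H]2OC[C@@H]3[C@H]2CO[C@@H]3c2cc(OC)c(O[C@H](CO)[C@H](O)c3cc(OC)c(OCc4ccccc4)c(OC)c3)c(OC)c2)ccc1OCc1ccccc1 | intermediate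
28 | (1R,2R)-1-(4-hydroxy-3,5-dimethoxyphenyl)-2-(4-{(1S,3aS,4R,6aS)-4-(4-hydroxy-3-methoxyphenyl)tetrahydro-1H,3H-furo[3,4-c]furan-1-yl}-2,6-dimethoxyphenoxy)propane-1,3-diol | COc1cc([C@@H]2OC[C@@H]3[C@H]2CO[C@@H]3c2cc(OC)c(O[C@H](CO)[C@H](O)c3cc(OC)c(O)c(OC)c3)c(OC)c2)ccc1O | target

**Step count and risks**

Total step count: 18. Longest linear sequence: 14 steps (steps 1–4, 8–13 and 15–18); steps 5–7 and step 14 are side branches.

Steps most likely to fail:

1. Step 10. The carbenoid may undergo 1,2-hydride migration from C8 to give a butenolide, may add to the electron-rich arenes, or may insert with poor endo/exo control. The fallback sets out from 8 and comes back at 16. Pinnick oxidation of aldehyde 10 (NaClO2, NaH2PO4, 2-methyl-2-butene) would give 4-(tert-butyldimethylsilyloxy)-3,5-dimethoxybenzoic acid F2. Steglich esterification of 8 with this acid (EDC, DMAP, CH2Cl2) would give the C9 aroyl ester F3. LiHMDS (2 equiv, THF, −78 °C) should then trigger an intramolecular Claisen (Dieckmann-type) acyl transfer from the C9 oxygen to C8', whose tetrahedral adduct is the cis-fused bicyclic hemiketal F4 (in equilibrium with the open hydroxy ketone). Ionic reduction (Et3SiH, BF3·OEt2, CH2Cl2, −78 °C) of the derived oxocarbenium ion should deliver hydride to the convex face, leaving the aryl group endo and giving 16.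

2. Step 8. The electron-rich imidate may rearrange to the N-benzyl trichloroacetamide, the acid may ionise the donor unproductively or remove the silyl group, and acid-catalysed lactone migration in 8 may compete. The fallback sets out from 8 and comes back at 13. Silylation (TMSCl, imidazole, CH2Cl2) would give the trimethylsilyl ether F1. Reductive etherification of F1 with aldehyde 10 (Et3SiH, cat. TMSOTf, CH2Cl2, −78 °C) should give 13 directly, with no benzylic electrophile and without the reduction and imidate steps.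

3. Step 16. The boron triflate may ionise the endo benzylic ether at C7' and let it epimerise to the exo isomer, enolisation may stall because boron is held by the many ether oxygens, and the aldolate may revert on work-up. The fallback sets out from 20 and comes back at 27. Williamson alkylation with ethyl bromoacetate (K2CO3, acetone) would give the ethyl aryloxyacetate F5. Its lithium enolate (LDA, THF, −78 °C) and aldehyde 25 would give the β-hydroxy ester F6 as a mixture of diastereomers. Dess–Martin oxidation would give the α-aryloxy-β-keto ester F7, which is configurationally labile at C8''. Noyori–Ikariya transfer hydrogenation with dynamic kinetic resolution (RuCl(p-cymene)[(S,S)-TsDPEN], amine-rich HCO2H–Et3N, CH2Cl2) is expected to give the syn (2S,3R) hydroxy ester F8; the antipodal catalyst would be used if the sense proved opposite. LiBH4 reduction of the ester would then give 27.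

**Further compounds**

F1 | step 8 | (4S,5R)-5-[4-(benzyloxy)-3-methoxyphenyl]-4-[(trimethylsilyloxy)methyl]dihydrofuran-2(3H)-one | O=C1C[C@@H](CO[Si](C)(C)C)[C@H](c2ccc(OCc3ccccc3)c(OC)c2)O1
F2 | step 10 | 4-(tert-butyldimethylsilyloxy)-3,5-dimethoxybenzoic acid | COc1cc(C(=O)O)cc(OC)c1O[Si](C)(C)C(C)(C)C
F3 | step 10 | {(2R,3S)-2-[4-(benzyloxy)-3-methoxyphenyl]-5-oxotetrahydrofuran-3-yl}methyl 4-(tert-butyldimethylsilyloxy)-3,5-dimethoxybenzoate | O=C1C[C@@H](COC(=O)c2cc(OC)c(O[Si](C)(C)C(C)(C)C)c(OC)c2)[C@H](c2ccc(OCc3ccccc3)c(OC)c2)O1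
F4 | step 10 | (3R,3aS,6aR)-3-[4-(benzyloxy)-3-methoxyphenyl]-6-[4-(tert-butyldimethylsilyloxy)-3,5-dimethoxyphenyl]-6-hydroxytetrahydro-1H,3H-furo[3,4-c]furan-1-one (hemiketal, C6 unassigned) | COc1cc([C@@H]2OC(=O)[C@@H]3[C@H]2COC3(O)c2cc(OC)c(O[Si](C)(C)C(C)(C)C)c(OC)c2)ccc1OCc1ccccc1
F5 | step 16 | ethyl 2-(4-{(1S,3aS,4R,6aS)-4-[4-(benzyloxy)-3-methoxyphenyl]tetrahydro-1H,3H-furo[3,4-c]furan-1-yl}-2,6-dimethoxyphenoxy)acetate | COc1cc([C@@H]2OC[C@@H]3[C@H]2CO[C@@H]3c2cc(OC)c(OCC(=O)OCC)c(OC)c2)ccc1OCc1ccccc1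
F6 | step 16 | ethyl 3-[4-(benzyloxy)-3,5-dimethoxyphenyl]-2-(4-{(1S,3aS,4R,6aS)-4-[4-(benzyloxy)-3-methoxyphenyl]tetrahydro-1H,3H-furo[3,4-c]furan-1-yl}-2,6-dimethoxyphenoxy)-3-hydroxypropanoate (mixture at C2 and C3) | COc1cc([C@@H]2OC[C@@H]3[C@H]2CO[C@@H]3c2cc(OC)c(OC(C(=O)OCC)C(O)c3cc(OC)c(OCc4ccccc4)c(OC)c3)c(OC)c2)ccc1OCc1ccccc1
F7 | step 16 | ethyl 3-[4-(benzyloxy)-3,5-dimethoxyphenyl]-2-(4-{(1S,3aS,4R,6aS)-4-[4-(benzyloxy)-3-methoxyphenyl]tetrahydro-1H,3H-furo[3,4-c]furan-1-yl}-2,6-dimethoxyphenoxy)-3-oxopropanoate (C2 labile) | COc1cc([C@@H]2OC[C@@H]3[C@H]2CO[C@@H]3c2cc(OC)c(OC(C(=O)OCC)C(=O)c3cc(OC)c(OCc4ccccc4)c(OC)c3)c(OC)c2)ccc1OCc1ccccc1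
F8 | step 16 | ethyl (2S,3R)-3-[4-(benzyloxy)-3,5-dimethoxyphenyl]-2-(4-{(1S,3aS,4R,6aS)-4-[4-(benzyloxy)-3-methoxyphenyl]tetrahydro-1H,3H-furo[3,4-c]furan-1-yl}-2,6-dimethoxyphenoxy)-3-hydroxypropanoate | COc1cc([C@@H]2OC[C@@H]3[C@H]2CO[C@@H]3c2cc(OC)c(O[C@H](C(=O)OCC)[C@H](O)c3cc(OC)c(OCc4ccccc4)c(OC)c3)c(OC)c2)ccc1OCc1ccccc1
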